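By 2.50 min the larch product had stopped climbing, and by 2.50 min the elm product had too, so I took the mean of the readings from then on as a plateau: 14.2% in larch and 52.3% in elm.

the same everywhere: starting material 0.10 M; enzyme 0.0013 mol%

|  | second substrate | remark | time |
|---|---|---|---|
| larch | 1.9 equiv | run made earlier |  |
| elm | 17 equiv | run made earlier |  |
| dawn | 1.50 equiv |  | 6.0 min |
| spring | 3.00 equiv |  | 6.0 min |
| autumn | 6.00 equiv |  | 6.0 min |
| winter | 12.0 equiv |  | 6.0 min |

| run | time / min | product / % |
|---|---|---|
| larch | 0.833 | 10.1 |
| larch | 1.50 | 13.6 |
| larch | 2.50 | 14.8 |
| larch | 3.00 | 13.9 |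
| larch | 4.00 | 14.1 |
| larch | 5.00 | 14.9 |
| larch | 6.00 | 13.2 |
| elm | 0.833 | 39.8 |
| elm | 1.50 | 49.0 |
| elm | 2.50 | 50.1 |
| elm | 3.00 | 53.3 |
| elm | 4.00 | 52.2 |
| elm | 5.00 | 51.9 |
| elm | 6.00 | 53.9 |

(each reading ± 1 percentage point)

- percent here means starting material units held: one homo dimer counts as two
- what is said of product includes idle complex
- reactions considered so far: starting material + enzyme <-> starting complex; second substrate + starting complex <-> ternary complex; ternary complex -> enzyme + product; 2 starting material -> homo dimer; enzyme -> spent catalyst; enzyme + product <-> idle complex
- the concentration of product that is asked is that of its free form alone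
- "hardly changes" means that all values lie within two and a half points (for a concentration: within two and a half percent of the largest)

* [product] (only what is free in solution) at the end for dawn, spring, autumn, winter, in this order
* the shape of the row from first to last (rises, then falls / falls, then rises / falls all the way / hardly changes / rises all the way)

This was my note for the bench. The four new flasks needed no longer wait, because 6.0 min lay inside the flat stretch of both earlier runs, later than its first reading at 2.50 min. Idle complex needed no correction either, because the enzyme charged, 1.30 × 10⁻⁶ M, was far less than the product at the larch plateau.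

Counting turnovers, each enzyme had made about 10900 in larch and 40200 in elm. I gave one number the name price: the equivalents of second substrate charged, times the share of starting material that did not become product, over the share that did. It was 11.5 in larch and 15.5 in elm. I drew a straight line through these two prices, rising 0.266 per equivalent. The line gave prices of 11.4, 11.8, 12.6 and 14.2. Product is then the starting charge times equivalents over price plus equivalents, which gave me 0.0116 M, 0.0203 M, 0.0323 M and 0.0458 M, a row that rises at each step.

The forecast read 0.0116 M, 0.0203 M, 0.0325 M and 0.0458 M, a row that rises all the way, “rising steadily with second substrate”.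

The flasks gave 0.0118 M, 0.0211 M, 0.0341 M and 0.0478 M, and the row rises all the way.

    starting material + enzyme ⇌ starting complex (K = 6.76 M⁻¹, k = 4.18 × 10⁵ M⁻¹ s⁻¹)
    second substrate + starting complex ⇌ ternary complex (K = 2.80 M⁻¹, k = 43200 M⁻¹ s⁻¹)
    ternary complex → enzyme + product (k = 1680 s⁻¹)
    2 starting material → homo dimer (k = 0.205 M⁻¹ s⁻¹)
    enzyme → spent catalyst (k = 0.0128 s⁻¹)
    enzyme + product ⇌ idle complex (K = 4.60 M⁻¹, k = 0.291 M⁻¹ s⁻¹)

Reckoned from free product, the price was 11.2 in spring, against 11.8 on the line, and 13.1 in winter, against 14.2. In dawn the first half-life of starting material by the homo dimer step alone was 0.407 min, shorter than the 0.903 min half-life of enzyme by its own death step alone. At 6.00 min dawn held 82.6% of its starting material as homo dimer and 97.9% of its catalyst as spent catalyst.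

The numbers in the tables were computed for substances that don't exist; scatter was added.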